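The dihydropyran ring of the chroman is cut at C2–C3 and O1–C8a. This exploits that the quaternary C2 and the ring oxygen O1 are the carbonyl group of a methyl ketone, all-E geranylgeranylacetone, while C3–C4–C4a–C8a is a 2-(2-bromoaryl)ethyl unit, nucleophilic at C3 and electrophilic at C8a. In one flask its Grignard reagent adds to the ketone under a chiral diamine–phenol ligand, which sets C2, and the magnesium alkoxide is O-arylated at C8a with a Pd(OAc)2/phosphine catalyst. The chain is then oxidised at its terminal methyl group and joined to a C20 sulfone whose (S)-carbinol comes from Sharpless epoxidation of farnesol and is carried as a propargylic alcohol.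

Key step: step 7

Remark 1: the target is read as 2S at C2 of the chroman and S at the side-chain carbinol C24' (side chain numbered C1' to C33' from the ring).
Remark 2 (assumption): geranylgeranylacetone is bought as the isomerically pure (5E,9E,13E) ketone; the 5E/5Z mixture is not suitable.
Remark 3: the enantiomer of the ligand that delivers the alkyl group to the Re face of the ketone is used in step 7.

Step 1
Reactants: 1 2,3-dimethylphenol
Product: 2 triisopropyl(2,3-dimethylphenoxy)silane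
Conditions: TIPSCl, imidazole, DMF, rt
Reagents that add atoms: chlorotriisopropylsilane, CC(C)[Si](Cl)(C(C)C)C(C)C
Why: Silyl ether formation; the bulky silyl group should survive the organometallic, basic and hydride steps, shield its ortho position in step 5 and leave with fluoride at the end.

Step 2
Reactants: 2 triisopropyl(2,3-dimethylphenoxy)silane
Product: 3 2-[3,4-dimethyl-5-(triisopropylsilyloxy)phenyl]-4,4,5,5-tetramethyl-1,3,2-dioxaborolane
Conditions: [Ir(OMe)(cod)]2 (1.5 mol%), 4,4'-di-tert-butyl-2,2'-bipyridine (3 mol%), B2pin2, hexane, 50 °C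
Reagents that add atoms: bis(pinacolato)diboron, CC1(C)OB(OC1(C)C)B1OC(C)(C)C(C)(C)O1
Why: Iridium-catalysed aromatic C–H borylation is sterically controlled and should go to the only ring position that has no ortho substituent.

Step 3
Reactants: 3 2-[3,4-dimethyl-5-(triisopropylsilyloxy)phenyl]-4,4,5,5-tetramethyl-1,3,2-dioxaborolane
Product: 4 (5-ethenyl-2,3-dimethylphenoxy)triisopropylsilane
Conditions: vinyl bromide (1 M in THF), Pd(dppf)Cl2 (3 mol%), K3PO4, THF/H2O, 60 °C, sealed tube
Reagents that add atoms: vinyl bromide, C=CBr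
Why: Suzuki–Miyaura coupling of the aryl boronate with vinyl bromide should give the styrene that carries the future C3 and C4.

Step 4
Reactants: 4 (5-ethenyl-2,3-dimethylphenoxy)triisopropylsilane
Product: 6 2-[3,4-dimethyl-5-(triisopropylsilyloxy)phenyl]ethanol, via alkylborane 5 (not isolated)
Conditions: 9-BBN, THF, 0 °C to rt; then aq. NaOAc, 30% H2O2, 0 °C to rt
Reagents that add atoms: hydrogen peroxide, OO
Why: Hydroboration–oxidation; 9-BBN adds anti-Markovnikov to the styrene and the buffered oxidation should spare the aryl silyl ether.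

Step 5
Reactants: 6 2-[3,4-dimethyl-5-(triisopropylsilyloxy)phenyl]ethanol
Product: 7 2-[2-bromo-3,4-dimethyl-5-(triisopropylsilyloxy)phenyl]ethanol
Conditions: NBS, MeCN, 0 °C
Reagents that add atoms: N-bromosuccinimide, O=C1CCC(=O)N1Br
Why: Electrophilic aromatic bromination should go para to the silyloxy group, because the ortho position lies between the bulky silyl ether and the side chain; this places bromine on the future C8a.

Step 6
Reactants: 7 2-[2-bromo-3,4-dimethyl-5-(triisopropylsilyloxy)phenyl]ethanol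
Product: 8 [4-bromo-5-(2-iodoethyl)-2,3-dimethylphenoxy]triisopropylsilane
Conditions: I2, PPh3, imidazole, CH2Cl2, 0 °C
Reagents that add atoms: iodine, II
Why: Appel-type iodination of the primary alcohol gives the precursor of the C3 nucleophile.

Step 7
Reactants: 8 [4-bromo-5-(2-iodoethyl)-2,3-dimethylphenoxy]triisopropylsilane; 9 (5E,9E,13E)-6,10,14,18-tetramethylnonadeca-5,9,13,17-tetraen-2-one
Product: 12 (2S)-2,7,8-trimethyl-2-[(3E,7E,11E)-4,8,12,16-tetramethylheptadeca-3,7,11,15-tetraen-1-yl]-6-(triisopropylsilyloxy)chroman, via Grignard reagent 10 (not isolated), via magnesium alkoxide 11 (not isolated)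
Conditions: Mg turnings, Et2O, 0 °C; added to the bromomagnesium phenoxide of the appropriate enantiomer of 2,4-di-tert-butyl-6-({[trans-2-(dimethylamino)cyclohexyl](methyl)amino}methyl)phenol (1.1 equiv, from the ligand and MeMgBr) in toluene, −82 °C; then 9, −82 °C; warmed to rt, Et2O removed; then Pd(OAc)2 (3 mol%), 2-(di-tert-butylphosphino)-1,1'-binaphthyl (4 mol%), Cs2CO3, toluene, 70 °C
Reagents that add atoms: none
Why: Magnesium inserts into the primary C–I bond of 8 (the hindered, electron-rich aryl bromide should be left), and the Grignard reagent 10, held by the tridentate ligand on magnesium, adds 1,2 to ketone 9 to form C2–C3; without work-up, zerovalent palladium (formed from Pd(OAc)2) inserts into the C8a–Br bond of 11, the alkoxide replaces bromide on palladium and C–O reductive elimination forms O1–C8a. The closest known reaction types are the ligand-mediated asymmetric addition of Grignard reagents to ketones and the palladium-catalysed intramolecular etherification of tertiary alcohols with aryl bromides (Buchwald–Hartwig type C–O coupling). The dihydropyran ring is closed by aryl–oxygen reductive elimination from a seven-membered oxapalladacycle, a six-membered ring closure at the aryl carbon. The new stereocentre C2 is set in the addition by the chiral ligand on magnesium (reagent control: attack on the Re face, ranked O > CH2 > CH3, gives S) and cannot be lost in the ring closure, because the C2–O bond is never broken and the carbinol carbon bears no hydrogen for β-hydride elimination. The step needs facial discrimination between a methyl and a primary alkyl arm, which rests on the ligand alone and is its weak point, and it needs C–O coupling to win over Heck reaction, which the six-membered geometry and the trisubstituted alkenes should secure.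

Step 8
Reactants: 12 (2S)-2,7,8-trimethyl-2-[(3E,7E,11E)-4,8,12,16-tetramethylheptadeca-3,7,11,15-tetraen-1-yl]-6-(triisopropylsilyloxy)chroman
Product: 13 (2E,6E,10E,14E)-2,6,10,14-tetramethyl-17-[(2S)-2,7,8-trimethyl-6-(triisopropylsilyloxy)chroman-2-yl]heptadeca-2,6,10,14-tetraen-1-ol
Conditions: SeO2 (0.2 equiv), t-BuOOH, salicylic acid (0.1 equiv), CH2Cl2, 0 °C to rt
Reagents that add atoms: tert-butyl hydroperoxide, CC(C)(C)OO (oxygen passed on by catalytic selenium dioxide, O=[Se]=O)
Why: Catalytic SeO2 allylic oxidation (ene reaction, then 2,3-sigmatropic shift) should attack the E-methyl group of the terminal, most accessible isopropylidene unit and give the E-allylic alcohol.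

Step 9
Reactants: 13 (2E,6E,10E,14E)-2,6,10,14-tetramethyl-17-[(2S)-2,7,8-trimethyl-6-(triisopropylsilyloxy)chroman-2-yl]heptadeca-2,6,10,14-tetraen-1-ol
Product: 14 (2S)-2-[(3E,7E,11E,15E)-17-bromo-4,8,12,16-tetramethylheptadeca-3,7,11,15-tetraen-1-yl]-2,7,8-trimethyl-6-(triisopropylsilyloxy)chroman
Conditions: CBr4, PPh3, CH2Cl2, 0 °C
Reagents that add atoms: carbon tetrabromide, BrC(Br)(Br)Br
Why: Appel bromination of the primary allylic alcohol should proceed without allylic transposition or loss of the E geometry.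

Step 10
Reactants: 15 (2E,6E)-farnesol
Product: 16 (2S,3S)-2,3-epoxyfarnesol, that is {(2S,3S)-3-[(3E)-4,8-dimethylnona-3,7-dien-1-yl]-3-methyloxiran-2-yl}methanol
Conditions: Ti(OiPr)4 (10 mol%), L-(+)-diethyl tartrate (12 mol%), t-BuOOH, 4 Å molecular sieves, CH2Cl2, −20 °C
Reagents that add atoms: tert-butyl hydroperoxide, CC(C)(C)OO
Why: Sharpless asymmetric epoxidation oxidises only the alkene of the allylic alcohol, and the L-(+)-tartrate ligand sets the future carbinol carbon as 3S (reagent control).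

Step 11
Reactants: 16 (2S,3S)-2,3-epoxyfarnesol
Product: 17 (2S,3R)-3-(chloromethyl)-2-[(3E)-4,8-dimethylnona-3,7-dien-1-yl]-2-methyloxirane
Conditions: PPh3, CCl4, NaHCO3, reflux
Reagents that add atoms: tetrachloromethane, ClC(Cl)(Cl)Cl
Why: Appel chlorination of the primary alcohol under buffered conditions should leave the epoxide and both stereocentres untouched.

Step 12
Reactants: 17 (2S,3R)-3-(chloromethyl)-2-[(3E)-4,8-dimethylnona-3,7-dien-1-yl]-2-methyloxirane
Product: 18 (3S,6E)-3,7,11-trimethyldodeca-6,10-dien-1-yn-3-ol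
Conditions: n-BuLi (3 equiv), THF, −78 to −30 °C; then aq. NH4Cl
Reagents that add atoms: none
Why: Base-induced double elimination of the epoxy chloride (deprotonation at CH2Cl, epoxide opening to the chlorovinyl alkoxide, loss of HCl) should give the terminal propargylic alcohol, and the C–O bond at the stereocentre is not broken, so S is kept.

Step 13
Reactants: 19 3-methylbut-2-en-1-yl acetate (prenyl acetate)
Product: 20 (2E)-4-hydroxy-3-methylbut-2-en-1-yl acetate
Conditions: SeO2 (0.3 equiv), t-BuOOH, CH2Cl2, rt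
Reagents that add atoms: tert-butyl hydroperoxide, CC(C)(C)OO (oxygen passed on by catalytic selenium dioxide, O=[Se]=O)
Why: SeO2 allylic oxidation should take the E-methyl group and give the E-allylic alcohol.

Step 14
Reactants: 20 (2E)-4-hydroxy-3-methylbut-2-en-1-yl acetate
Product: 21 (2E)-4-bromo-3-methylbut-2-en-1-yl acetate
Conditions: CBr4, PPh3, CH2Cl2, 0 °C
Reagents that add atoms: carbon tetrabromide, BrC(Br)(Br)Br
Why: Appel bromination gives the differentiated C5 unit, with the bromide at the methyl-bearing end and the acetate at the other.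

Step 15
Reactants: 18 (3S,6E)-3,7,11-trimethyldodeca-6,10-dien-1-yn-3-ol; 21 (2E)-4-bromo-3-methylbut-2-en-1-yl acetate
Product: 22 (2E,7S,10E)-7-hydroxy-3,7,11,15-tetramethylhexadeca-2,10,14-trien-5-yn-1-yl acetate
Conditions: CuI (0.2 equiv), NaI (0.2 equiv), K2CO3, DMF, rt
Reagents that add atoms: none
Why: Copper-mediated coupling of the terminal alkyne (as copper acetylide) with the primary allylic bromide should form C21'–C22' at the unhindered carbon and tolerate the free tertiary alcohol and the acetate.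

Step 16
Reactants: 22 (2E,7S,10E)-7-hydroxy-3,7,11,15-tetramethylhexadeca-2,10,14-trien-5-yn-1-yl acetate
Product: 23 (2E,7S,10E)-3,7,11,15-tetramethyl-1-(phenylsulfonyl)hexadeca-2,10,14-trien-5-yn-7-ol
Conditions: Pd(PPh3)4 (5 mol%), PhSO2Na, THF/MeOH, rt
Reagents that add atoms: sodium benzenesulfinate, [Na+].[O-]S(=O)c1ccccc1
Why: Palladium-catalysed allylic substitution (Tsuji–Trost) of the acetate by sulfinate should occur at the unsubstituted allyl terminus with retention of the E geometry.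

Step 17
Reactants: 23 (2E,7S,10E)-3,7,11,15-tetramethyl-1-(phenylsulfonyl)hexadeca-2,10,14-trien-5-yn-7-ol; 14 (2S)-2-[(3E,7E,11E,15E)-17-bromo-4,8,12,16-tetramethylheptadeca-3,7,11,15-tetraen-1-yl]-2,7,8-trimethyl-6-(triisopropylsilyloxy)chroman
Product: 24 (2S)-2-[(3E,7E,11E,15E,19E,24S,27E)-24-hydroxy-4,8,12,16,20,24,28,32-octamethyl-18-(phenylsulfonyl)tritriaconta-3,7,11,15,19,27,31-heptaen-22-yn-1-yl]-2,7,8-trimethyl-6-(triisopropylsilyloxy)chroman (both epimers at C18')
Conditions: n-BuLi (2.1 equiv), THF/DMPU, −78 °C; then 14, −78 to −20 °C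
Reagents that add atoms: none
Why: Alkylation of the allylic sulfone carbanion (used as the alkoxide–carbanion dianion) by the allylic bromide is the classical head-to-tail union of prenyl units and should form C17'–C18' without touching either alkene.

Step 18
Reactants: 24 the sulfone described in step 17
Product: 25 (2S)-2-[(3E,7E,11E,15E,19E,24S,27E)-24-hydroxy-4,8,12,16,20,24,28,32-octamethyltritriaconta-3,7,11,15,19,27,31-heptaen-22-yn-1-yl]-2,7,8-trimethyl-6-(triisopropylsilyloxy)chroman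
Conditions: Pd(dppp)Cl2 (5 mol%), LiBHEt3, THF, 0 °C
Reagents that add atoms: none
Why: Palladium-catalysed reductive desulfonylation of the allylic sulfone should deliver hydride to the less substituted terminus of the allyl intermediate, so the trisubstituted E-alkene stays in place.

Step 19
Reactants: 25 the enyne described in step 18
Product: 26 (2S)-2-[(3E,7E,11E,15E,19E,22E,24S,27E)-24-hydroxy-4,8,12,16,20,24,28,32-octamethyltritriaconta-3,7,11,15,19,22,27,31-octaen-1-yl]-2,7,8-trimethyl-6-(triisopropylsilyloxy)chroman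
Conditions: NaAlH2(OCH2CH2OMe)2, THF, 0 °C to rt; then aq. potassium sodium tartrate
Reagents that add atoms: none
Why: Hydroxyl-directed trans-hydroalumination of the propargylic alcohol followed by protonolysis should give the E-allylic alcohol and leave the isolated alkenes alone.

Step 20
Reactants: 26 the silyl ether described in step 19
Product: 27 (2S)-2-[(3E,7E,11E,15E,19E,22E,24S,27E)-24-hydroxy-4,8,12,16,20,24,28,32-octamethyltritriaconta-3,7,11,15,19,22,27,31-octaen-1-yl]-2,7,8-trimethylchroman-6-ol (target)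
Conditions: Bu4NF, THF, 0 °C
Reagents that add atoms: none
Why: Fluoride cleavage of the aryl silyl ether is neutral enough to spare the tertiary allylic alcohol and the polyene; any phenol already set free in step 19 is the target itself.

Compound list
1 | 2,3-dimethylphenol | Cc1cccc(O)c1C | starting material
2 | triisopropyl(2,3-dimethylphenoxy)silane | Cc1cccc(O[Si](C(C)C)(C(C)C)C(C)C)c1C | intermediate
3 | 2-[3,4-dimethyl-5-(triisopropylsilyloxy)phenyl]-4,4,5,5-tetramethyl-1,3,2-dioxaborolane | Cc1cc(B2OC(C)(C)C(C)(C)O2)cc(O[Si](C(C)C)(C(C)C)C(C)C)c1C | intermediate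
4 | (5-ethenyl-2,3-dimethylphenoxy)triisopropylsilane | C=Cc1cc(C)c(C)c(O[Si](C(C)C)(C(C)C)C(C)C)c1 | intermediate
5 | 9-{2-[3,4-dimethyl-5-(triisopropylsilyloxy)phenyl]ethyl}-9-borabicyclo[3.3.1]nonane | C1CC2CCCC(C1)B2CCc1cc(C)c(C)c(O[Si](C(C)C)(C(C)C)C(C)C)c1 | intermediate (not isolated)
6 | 2-[3,4-dimethyl-5-(triisopropylsilyloxy)phenyl]ethanol | OCCc1cc(C)c(C)c(O[Si](C(C)C)(C(C)C)C(C)C)c1 | intermediate
7 | 2-[2-bromo-3,4-dimethyl-5-(triisopropylsilyloxy)phenyl]ethanol | OCCc1cc(O[Si](C(C)C)(C(C)C)C(C)C)c(C)c(C)c1Br | intermediate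
8 | [4-bromo-5-(2-iodoethyl)-2,3-dimethylphenoxy]triisopropylsilane | ICCc1cc(O[Si](C(C)C)(C(C)C)C(C)C)c(C)c(C)c1Br | intermediate
9 | (5E,9E,13E)-6,10,14,18-tetramethylnonadeca-5,9,13,17-tetraen-2-one (all-E geranylgeranylacetone) | CC(C)=CCC/C(C)=C/CC/C(C)=C/CC/C(C)=C/CCC(C)=O | starting material
10 | {2-[2-bromo-3,4-dimethyl-5-(triisopropylsilyloxy)phenyl]ethyl}magnesium iodide | I[Mg]CCc1cc(O[Si](C(C)C)(C(C)C)C(C)C)c(C)c(C)c1Br | intermediate (not isolated)
11 | iodomagnesium (3S,6E,10E,14E)-1-[2-bromo-3,4-dimethyl-5-(triisopropylsilyloxy)phenyl]-3,7,11,15,19-pentamethylicosa-6,10,14,18-tetraen-3-olate | CC(C)=CCC/C(C)=C/CC/C(C)=C/CC/C(C)=C/CC[C@](C)(O[Mg]I)CCc1cc(O[Si](C(C)C)(C(C)C)C(C)C)c(C)c(C)c1Br | intermediate (not isolated)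
12 | (2S)-2,7,8-trimethyl-2-[(3E,7E,11E)-4,8,12,16-tetramethylheptadeca-3,7,11,15-tetraen-1-yl]-6-(triisopropylsilyloxy)chroman | CC(C)=CCC/C(C)=C/CC/C(C)=C/CC/C(C)=C/CC[C@@]1(C)CCc2cc(O[Si](C(C)C)(C(C)C)C(C)C)c(C)c(C)c2O1 | intermediate
13 | (2E,6E,10E,14E)-2,6,10,14-tetramethyl-17-[(2S)-2,7,8-trimethyl-6-(triisopropylsilyloxy)chroman-2-yl]heptadeca-2,6,10,14-tetraen-1-ol | OC/C(C)=C/CC/C(C)=C/CC/C(C)=C/CC/C(C)=C/CC[C@@]1(C)CCc2cc(O[Si](C(C)C)(C(C)C)C(C)C)c(C)c(C)c2O1 | intermediate
14 | (2S)-2-[(3E,7E,11E,15E)-17-bromo-4,8,12,16-tetramethylheptadeca-3,7,11,15-tetraen-1-yl]-2,7,8-trimethyl-6-(triisopropylsilyloxy)chroman | BrC/C(C)=C/CC/C(C)=C/CC/C(C)=C/CC/C(C)=C/CC[C@@]1(C)CCc2cc(O[Si](C(C)C)(C(C)C)C(C)C)c(C)c(C)c2O1 | intermediate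
15 | (2E,6E)-farnesol | CC(C)=CCC/C(C)=C/CC/C(C)=C/CO | starting material
16 | (2S,3S)-2,3-epoxyfarnesol | CC(C)=CCC/C(C)=C/CC[C@]1(C)O[C@H]1CO | intermediate
17 | (2S,3R)-3-(chloromethyl)-2-[(3E)-4,8-dimethylnona-3,7-dien-1-yl]-2-methyloxirane | CC(C)=CCC/C(C)=C/CC[C@]1(C)O[C@H]1CCl | intermediate
18 | (3S,6E)-3,7,11-trimethyldodeca-6,10-dien-1-yn-3-ol | CC(C)=CCC/C(C)=C/CC[C@](C)(O)C#C | intermediate
19 | 3-methylbut-2-en-1-yl acetate | CC(C)=CCOC(C)=O | starting material
20 | (2E)-4-hydroxy-3-methylbut-2-en-1-yl acetate | OC/C(C)=C/COC(C)=O | intermediate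
21 | (2E)-4-bromo-3-methylbut-2-en-1-yl acetate | BrC/C(C)=C/COC(C)=O | intermediate
22 | (2E,7S,10E)-7-hydroxy-3,7,11,15-tetramethylhexadeca-2,10,14-trien-5-yn-1-yl acetate | CC(C)=CCC/C(C)=C/CC[C@](C)(O)C#CC/C(C)=C/COC(C)=O | intermediate
23 | (2E,7S,10E)-3,7,11,15-tetramethyl-1-(phenylsulfonyl)hexadeca-2,10,14-trien-5-yn-7-ol | CC(C)=CCC/C(C)=C/CC[C@](C)(O)C#CC/C(C)=C/CS(=O)(=O)c1ccccc1 | intermediate
24 | (2S)-2-[(3E,7E,11E,15E,19E,24S,27E)-24-hydroxy-4,8,12,16,20,24,28,32-octamethyl-18-(phenylsulfonyl)tritriaconta-3,7,11,15,19,27,31-heptaen-22-yn-1-yl]-2,7,8-trimethyl-6-(triisopropylsilyloxy)chroman, both epimers at C18' | CC(C)=CCC/C(C)=C/CC[C@](C)(O)C#CC/C(C)=C/C(S(=O)(=O)c1ccccc1)C/C(C)=C/CC/C(C)=C/CC/C(C)=C/CC/C(C)=C/CC[C@@]2(C)CCc3cc(O[Si](C(C)C)(C(C)C)C(C)C)c(C)c(C)c3O2 | intermediate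
25 | (2S)-2-[(3E,7E,11E,15E,19E,24S,27E)-24-hydroxy-4,8,12,16,20,24,28,32-octamethyltritriaconta-3,7,11,15,19,27,31-heptaen-22-yn-1-yl]-2,7,8-trimethyl-6-(triisopropylsilyloxy)chroman | CC(C)=CCC/C(C)=C/CC[C@](C)(O)C#CC/C(C)=C/CC/C(C)=C/CC/C(C)=C/CC/C(C)=C/CC/C(C)=C/CC[C@@]1(C)CCc2cc(O[Si](C(C)C)(C(C)C)C(C)C)c(C)c(C)c2O1 | intermediate
26 | (2S)-2-[(3E,7E,11E,15E,19E,22E,24S,27E)-24-hydroxy-4,8,12,16,20,24,28,32-octamethyltritriaconta-3,7,11,15,19,22,27,31-octaen-1-yl]-2,7,8-trimethyl-6-(triisopropylsilyloxy)chroman | CC(C)=CCC/C(C)=C/CC[C@](C)(O)/C=C/C/C(C)=C/CC/C(C)=C/CC/C(C)=C/CC/C(C)=C/CC/C(C)=C/CC[C@@]1(C)CCc2cc(O[Si](C(C)C)(C(C)C)C(C)C)c(C)c(C)c2O1 | intermediate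
27 | (2S)-2-[(3E,7E,11E,15E,19E,22E,24S,27E)-24-hydroxy-4,8,12,16,20,24,28,32-octamethyltritriaconta-3,7,11,15,19,22,27,31-octaen-1-yl]-2,7,8-trimethylchroman-6-ol | CC(C)=CCC/C(C)=C/CC[C@](C)(O)/C=C/C/C(C)=C/CC/C(C)=C/CC/C(C)=C/CC/C(C)=C/CC/C(C)=C/CC[C@@]1(C)CCc2cc(O)c(C)c(C)c2O1 | target

Total step count: 20. Longest linear sequence: 13 steps (steps 1 to 9, then 17 to 20).

Steps most likely to fail

Step 7. The addition may show low facial discrimination between the methyl and the primary alkyl arm of the ketone, since this ligand class is at its best with aryl ketones. The hindered magnesium alkoxide may also pass slowly onto palladium. The fallback sets out from ketone 9 and iodide 8, returns at chroman 12, and makes the stereocentre stereospecifically instead. Ketone 9 is reduced with an (S)-selective alcohol dehydrogenase (NADPH, 2-propanol) to (2S,5E,9E,13E)-6,10,14,18-tetramethylnonadeca-5,9,13,17-tetraen-2-ol F1, which is acylated with 2,4,6-triisopropylbenzoyl chloride (pyridine, DMAP) to the hindered benzoate F2. Iodide 8 is turned into the pinacol boronate 2-{2-[2-bromo-3,4-dimethyl-5-(triisopropylsilyloxy)phenyl]ethyl}-4,4,5,5-tetramethyl-1,3,2-dioxaborolane F3 (B2pin2, CuI, PPh3, LiOMe, DMF). F2 is lithiated next to oxygen (s-BuLi, TMEDA, cyclopentyl methyl ether, −60 °C; the ester carbonyl directs the base) and trapped with F3. The boronate complex undergoes 1,2-migration (MgBr2, MeOH, warming) to the tertiary boronic ester F4. Oxidation (H2O2, NaOH) gives the tertiary alcohol (3S,6E,10E,14E)-1-[2-bromo-3,4-dimethyl-5-(triisopropylsilyloxy)phenyl]-3,7,11,15,19-pentamethylicosa-6,10,14,18-tetraen-3-ol F5. Lithiation and borylation go with retention and the migration with inversion, so (S)-F1 should lead to (S)-F5. The etherification of step 7 (Pd(OAc)2, 2-(di-tert-butylphosphino)-1,1'-binaphthyl, Cs2CO3, toluene, 70 °C), run on its own, then closes F5 to 12.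

Step 8. Oxidation may also occur at internal allylic positions, and the product may be over-oxidised to the enal at low conversion. The fallback sets out from 12, returns at 13, and rebuilds the terminus by cleavage and olefination. In aqueous THF, NBS should pick the terminal alkene and give the bromohydrin F6, which K2CO3 in MeOH closes to the terminal epoxide F7. HIO4 cleaves F7 to the aldehyde F8 with loss of acetone. A Wittig reaction with ethyl 2-(triphenylphosphoranylidene)propanoate gives the E-configured unsaturated ester F9, and i-Bu2AlH reduces it to 13.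

Step 18. Hydride may be delivered to the wrong terminus of the allyl–palladium intermediate, with migration of the C19'–C20' double bond, and palladium hydride may partly reduce the alkyne. The fallback sets out from acetate 22 and bromide 14, returns at target 27, and replaces the sulfone by an allylbarium coupling. NaAlH2(OCH2CH2OMe)2 reduces 22 to (2E,5E,7S,10E)-3,7,11,15-tetramethylhexadeca-2,5,10,14-tetraene-1,7-diol F10 (alkyne to E-alkene, acetate removed). The primary allylic alcohol is chlorinated selectively (MsCl, 2,4,6-collidine, LiCl, DMF, 0 °C) to the chloride F11, and the tertiary alcohol is silylated (TMSCl, imidazole) to the trimethylsilyl ether F12. Activated barium (from BaI2 and lithium biphenylide, THF, −78 °C) converts F12 into the allylbarium reagent, which should couple with 14 at its unsubstituted terminus with retention of geometry to give the bis-silyl ether F13. Bu4NF, as in step 20, removes both silyl groups and gives 27.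

Further compounds
F1 | step 7 | (2S,5E,9E,13E)-6,10,14,18-tetramethylnonadeca-5,9,13,17-tetraen-2-ol | CC(C)=CCC/C(C)=C/CC/C(C)=C/CC/C(C)=C/CC[C@H](C)O
F2 | step 7 | (2S,5E,9E,13E)-6,10,14,18-tetramethylnonadeca-5,9,13,17-tetraen-2-yl 2,4,6-triisopropylbenzoate | CC(C)=CCC/C(C)=C/CC/C(C)=C/CC/C(C)=C/CC[C@H](C)OC(=O)c1c(C(C)C)cc(C(C)C)cc1C(C)C
F3 | step 7 | 2-{2-[2-bromo-3,4-dimethyl-5-(triisopropylsilyloxy)phenyl]ethyl}-4,4,5,5-tetramethyl-1,3,2-dioxaborolane | CC1(C)OB(CCc2cc(O[Si](C(C)C)(C(C)C)C(C)C)c(C)c(C)c2Br)OC1(C)C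
F4 | step 7 | 2-{(3R,6E,10E,14E)-1-[2-bromo-3,4-dimethyl-5-(triisopropylsilyloxy)phenyl]-3,7,11,15,19-pentamethylicosa-6,10,14,18-tetraen-3-yl}-4,4,5,5-tetramethyl-1,3,2-dioxaborolane | CC(C)=CCC/C(C)=C/CC/C(C)=C/CC/C(C)=C/CC[C@](C)(B1OC(C)(C)C(C)(C)O1)CCc1cc(O[Si](C(C)C)(C(C)C)C(C)C)c(C)c(C)c1Br
F5 | step 7 | (3S,6E,10E,14E)-1-[2-bromo-3,4-dimethyl-5-(triisopropylsilyloxy)phenyl]-3,7,11,15,19-pentamethylicosa-6,10,14,18-tetraen-3-ol | CC(C)=CCC/C(C)=C/CC/C(C)=C/CC/C(C)=C/CC[C@](C)(O)CCc1cc(O[Si](C(C)C)(C(C)C)C(C)C)c(C)c(C)c1Br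
F6 | step 8 | terminal bromohydrin of 12, (2S)-2-[(3E,7E,11E)-15-bromo-16-hydroxy-4,8,12,16-tetramethylheptadeca-3,7,11-trien-1-yl]-2,7,8-trimethyl-6-(triisopropylsilyloxy)chroman, both epimers at C15' | CC(C)(O)C(Br)CC/C(C)=C/CC/C(C)=C/CC/C(C)=C/CC[C@@]1(C)CCc2cc(O[Si](C(C)C)(C(C)C)C(C)C)c(C)c(C)c2O1
F7 | step 8 | terminal epoxide of 12, (2S)-2-[(3E,7E,11E)-13-(3,3-dimethyloxiran-2-yl)-4,8,12-trimethyltrideca-3,7,11-trien-1-yl]-2,7,8-trimethyl-6-(triisopropylsilyloxy)chroman, both epimers at the oxirane | CC1(C)OC1CC/C(C)=C/CC/C(C)=C/CC/C(C)=C/CC[C@@]2(C)CCc3cc(O[Si](C(C)C)(C(C)C)C(C)C)c(C)c(C)c3O2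
F8 | step 8 | (4E,8E,12E)-4,8,12-trimethyl-15-[(2S)-2,7,8-trimethyl-6-(triisopropylsilyloxy)chroman-2-yl]pentadeca-4,8,12-trienal | O=CCC/C(C)=C/CC/C(C)=C/CC/C(C)=C/CC[C@@]1(C)CCc2cc(O[Si](C(C)C)(C(C)C)C(C)C)c(C)c(C)c2O1
F9 | step 8 | ethyl (2E,6E,10E,14E)-2,6,10,14-tetramethyl-17-[(2S)-2,7,8-trimethyl-6-(triisopropylsilyloxy)chroman-2-yl]heptadeca-2,6,10,14-tetraenoate | CCOC(=O)/C(C)=C/CC/C(C)=C/CC/C(C)=C/CC/C(C)=C/CC[C@@]1(C)CCc2cc(O[Si](C(C)C)(C(C)C)C(C)C)c(C)c(C)c2O1
F10 | step 18 | (2E,5E,7S,10E)-3,7,11,15-tetramethylhexadeca-2,5,10,14-tetraene-1,7-diol | CC(C)=CCC/C(C)=C/CC[C@](C)(O)/C=C/C/C(C)=C/CO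
F11 | step 18 | (2E,5E,7S,10E)-1-chloro-3,7,11,15-tetramethylhexadeca-2,5,10,14-tetraen-7-ol | CC(C)=CCC/C(C)=C/CC[C@](C)(O)/C=C/C/C(C)=C/CCl
F12 | step 18 | {[(2E,5E,7S,10E)-1-chloro-3,7,11,15-tetramethylhexadeca-2,5,10,14-tetraen-7-yl]oxy}trimethylsilane | CC(C)=CCC/C(C)=C/CC[C@](C)(O[Si](C)(C)C)/C=C/C/C(C)=C/CCl
F13 | step 18 | trimethylsilyl ether of 26 at the C24' oxygen | CC(C)=CCC/C(C)=C/CC[C@](C)(O[Si](C)(C)C)/C=C/C/C(C)=C/CC/C(C)=C/CC/C(C)=C/CC/C(C)=C/CC/C(C)=C/CC[C@@]1(C)CCc2cc(O[Si](C(C)C)(C(C)C)C(C)C)c(C)c(C)c2O1
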